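## Analysis of the target

CNP0313204.1 is the flavanone (2S)-2-(3,4-dimethoxyphenyl)-6-hydroxy-5,7-dimethoxychroman-4-one (13), in which benzo ring A (C4a, C5 to C8, C8a) is fused to the dihydropyranone ring C (O1, C2, C3, C4) and the 3,4-dimethoxyphenyl ring B sits on C2. Ring A carries methoxy groups at C5 and C7, a free hydroxyl at C6 between them, and hydrogen only at C8. The single stereocentre is C2 (S); it is benzylic to the electron-rich ring B, bonded to the aryl ether oxygen O1 and β to the C4 ketone, so no neighbouring centre can relay stereochemistry to it. It is also easily lost, because a C3 enolate can expel O1 (retro-oxa-Michael) and strong acid can ionise the C2–O1 bond. The C6 phenol lies para to O1 in a hydroquinone-type array, is oxidation-prone, and has to be kept distinct from the other oxygens of ring A. The difficulty is therefore not the skeleton but setting C2 absolutely without an internal control element, and then keeping base away from the finished β-aryloxy ketone while the C6 oxygen stays masked. The strategy rests on the C3 methylene/C4 ketone pair of ring C: a ketone beside a CH2 is the hydrolysis product of an enol ether C3=C4, and a 4-silyloxy-2H-chromene with that double bond can be closed by olefin metathesis between an O1-bound 1-arylallyl group and a silyl enol ether on C4a.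

## Retrosynthetic reasoning

**13 ⇒ 12 (C6 O–benzyl bond).** The free C6 hydroxyl is revealed last from the benzyl ether 12. A benzyl group tolerates every earlier reagent and leaves under neutral conditions, which is what the base-labile C2 centre requires.

**12 ⇒ 11 (C4 ketone back to an enol ether).** The ketone of 12 is traced to the cyclic silyl enol ether 11, a 4-silyloxy-2H-chromene. No skeletal bond is cut. The forward step only has to put a proton on C3 and take silicon off oxygen without leaving a free enolate long enough to open ring C.

**11 ⇒ 10 (C3=C4, the central cut).** The C3=C4 double bond of 11 is cut by ring-closing metathesis, giving the acyclic diene 10. In 10, C3 is the internal carbon of a vinyl group on the C2 carbinol carbon and C4 is the oxygenated carbon of a silyl enol ether on ring A. This cut is preferred because it leaves C2 untouched, delivers C4 at the ketone oxidation level, and reduces ring C to two alkenes that are each one step from a carbonyl group or an allyl unit. The forward reaction must join a monosubstituted alkene to a hindered 1,1-disubstituted enol ether and expel both terminal methylenes.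

**10 ⇒ 9 (O–Si bond).** The silyl enol ether of 10 comes from the methyl ketone 9 by soft enolisation. Only the acetyl methyl group can enolise, so no regiochemical question arises.

**9 ⇒ 5 + 7 (O1–C2 bond).** The O1–C2 ether bond of 9 is cut between the phenol oxygen of the ortho-hydroxyacetophenone 5 (reacting as its lithium aryloxide 8) and the cinnamyl-type carbonate 7. This is the only bond whose formation can create C2 from two achiral pieces. A branched-selective, iridium-catalysed allylic etherification sets the S configuration under catalyst control and at the same time installs the vinyl group needed for the metathesis.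

**7 ⇒ 6.** The carbonate 7 is the activated form of the commercial allylic alcohol 6. One acylation of the hydroxyl is all that is needed.

**5 ⇒ 4 ⇒ 3 ⇒ 1 (ring A).** The benzyl group of 5 is removed retrosynthetically to the dihydroxyketone 4. Its chelated hydroxyl is the less reactive one, so the non-chelated C6-type hydroxyl can be benzylated selectively. The acetyl group of 4 is cut from the ring (C4a–C4 bond) to give the symmetrical hydroquinone 3. Its two free ring positions are equivalent, so the acylation has only one possible outcome. Hydroquinone 3 is the formyl-to-hydroxyl exchange product of the aldehyde 1, which already holds the C5, C6 and C7 oxygens in the right order.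

## Alternatives that were turned down

Alternative 1: ring A is built last by a polyketide-type Claisen cyclisation and aromatisation.
- Disconnection and forward reaction: the C4a–C5 bond is cut, which unravels ring A into a tricarbonyl chain hanging from C8a of a preformed, enantioenriched ring C. The substrate is ethyl 2-(benzyloxy)-4-[(2S)-2-(3,4-dimethoxyphenyl)-4-oxo-3,4-dihydro-2H-pyran-6-yl]-3-oxobutanoate (A2). In the forward direction base would turn A2 into its extended dienolate through the side-chain methylene, C4a would attack the ester carbonyl, the alkoxide would leave, and enolisation would aromatise ring A. The product would be (2S)-6-(benzyloxy)-2-(3,4-dimethoxyphenyl)-5,7-dihydroxychroman-4-one (A1).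
- In its favour: the plan mirrors the biosynthesis and needs no late-transition-metal catalyst. The oxygen pattern of ring A is fixed by the chain of A2, and C2 could be set early by a catalytic hetero-Diels–Alder reaction.
- Against it: A2 is a self-condensing tricarbonyl compound that takes several C-acylation steps to assemble. The cyclisation is strongly basic on a substrate whose C2 centre sits β to a carbonyl group with a ring-oxygen leaving group, so ring opening and racemisation are built in. A1 would then need two O-methylations, one of them at the chelated C5 hydroxyl under forcing basic conditions, before debenzylation.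
- Comparison: this plan is as strong or stronger on the regiochemical security of ring A and on reagent cost. The chosen route offers in its place a ring A bought intact in 1, fewer steps, and no base once C2 exists.

Alternative 2: an iminium-catalysed oxa-Michael–aldol domino that carries a sacrificial formyl group.
- Disconnection and forward reaction: O1–C2 and C3–C4 are cut together, with one extra carbon left on C3. The partners are 3-(benzyloxy)-6-hydroxy-2,4-dimethoxybenzaldehyde (A4) and (E)-3-(3,4-dimethoxyphenyl)prop-2-enal (A5). A diarylprolinol silyl ether would activate A5 as an iminium ion, the phenol oxygen of A4 would add to its β-carbon, and the resulting enamine would condense with the aryl aldehyde. The product would be (2R)-6-(benzyloxy)-2-(3,4-dimethoxyphenyl)-5,7-dimethoxy-2H-chromene-3-carbaldehyde (A3), which has the spatial arrangement at C2 that the target needs.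
- In its favour: the domino is well established for salicylaldehydes and enals, is metal-free, and forms two ring bonds and C2 in one operation from simple partners. Judged on the ring-forming step alone it is at least as secure as the chosen route, and cheaper.
- Against it: A3 has one carbon too many and no oxygen at C4. The formyl group would have to be excised by decarbonylation or oxidative degradation, and the resulting styrene-type C3=C4 bond would then have to be oxidised at C4 and not at C3. All of this would run on a 2-aryl-2H-chromene that can open electrocyclically and lose C2. A4 is also a di-ortho-substituted, electron-rich aldehyde and A5 gives a poorly electrophilic iminium ion, so the reversible oxa-Michael step may erode the enantiopurity.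
- Comparison: the chosen route forms the same C3=C4 bond with C4 already at the ketone oxidation level and no carbon to remove, so it avoids three or four corrective steps after the ring closure.

Alternative 3: a formal [4+2] reaction of an aryl oxocarbenium ion with a ketene acetal.
- Disconnection and forward reaction: C2–C3 and C4–C4a are cut, inserting a two-carbon ketene unit between the acetal carbon and ring A. The partners are the racemic mixed acetal 2-(benzyloxy)-5-[(3,4-dimethoxyphenyl)(methoxy)methoxy]-1,3-dimethoxybenzene (A7) and 1,1-diethoxyethene (A8). A chiral confined Brønsted acid would ionise A7, A8 would add to the oxocarbenium carbon, and the ortho carbon of ring A would trap the dialkoxycarbenium ion. The product would be (2S)-6-(benzyloxy)-4,4-diethoxy-2-(3,4-dimethoxyphenyl)-5,7-dimethoxychroman (A6).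
- In its favour: it is the most convergent and the shortest plan. Two C–C bonds, ring C and C2 would arise in one step, and C4 would arrive in A6 as a masked ketone. Hydrolysis of the ketal A6 would lead to 12, and debenzylation would finish the synthesis.
- Against it: the cascade to A6 has no close precedent. The aryloxy group of A7 is a better nucleofuge than its methoxy group, so ionisation can cut the very O1–C2 link the plan needs. A8 is protonated and oligomerised by strong acids. The dialkoxycarbenium ion is more likely to collapse to an ester than to attack a hindered arene carbon, and ring A can alkylate the oxocarbenium ion directly. Facial control over an unhindered aryl oxocarbenium ion in a chiral ion pair is unproven for this substitution pattern.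
- Comparison: this plan is clearly stronger on step economy. The chosen route offers reaction types that all have precedent, and it separates the stereo-defining step from the ring closure so that each can be optimised alone.

Key step: step 7

Assumption: the (Sa,Sc,Sc) enantiomer of the binaphthol-derived N,N-bis(1-phenylethyl)phosphoramidite is taken to give the (S)-configured branched ether in step 5. If the sense of induction proves opposite on this substrate, the mirror-image ligand is used with no other change. Compounds 1 and 6 are taken as purchased.

## Route

Step 1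
Reactants: 1 syringaldehyde (4-hydroxy-3,5-dimethoxybenzaldehyde)
Product: 3 2,6-dimethoxybenzene-1,4-diol, via 4-hydroxy-3,5-dimethoxyphenyl formate 2 (not isolated)
Conditions: 30% aq H2O2 (1.1 equiv), NaOH (2 equiv), degassed H2O, 0 °C → rt, N2; then 2 M HCl
Reagents that add atoms: hydrogen peroxide, OO
Why: Dakin oxidation; hydroperoxide adds to the aldehyde of the para-phenoxide, the very electron-rich aryl group migrates to oxygen, and the aryl formate 2 is saponified in the same flask; exclusion of air keeps the hydroquinone from oxidising to the quinone.

Step 2
Reactants: 3 2,6-dimethoxybenzene-1,4-diol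
Product: 4 1-(3,6-dihydroxy-2,4-dimethoxyphenyl)ethan-1-one
Conditions: AcOH, BF3·OEt2 (3 equiv), 85 °C, N2; then aq NaOAc
Reagents that add atoms: acetic acid, CC(=O)O
Why: Friedel–Crafts C-acylation of an activated phenol; the only two free ring positions of 3 are equivalent (each ortho to the unhindered hydroxyl and ortho/para to methoxy groups), so a single regioisomer is possible, and the aryl ketone formed deactivates the ring against a second acylation.

Step 3
Reactants: 4 1-(3,6-dihydroxy-2,4-dimethoxyphenyl)ethan-1-one
Product: 5 1-[3-(benzyloxy)-6-hydroxy-2,4-dimethoxyphenyl]ethan-1-one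
Conditions: BnBr (1.05 equiv), K2CO3 (1.2 equiv), acetone, 56 °C, N2
Reagents that add atoms: benzyl bromide, BrCc1ccccc1
Why: Williamson etherification; the hydroxyl ortho to the acetyl group is locked in a hydrogen bond to the carbonyl and is the poorer nucleophile, so one equivalent of halide should alkylate the non-chelated hydroxyl between the two methoxy groups, as is usual for 2,5-dihydroxyacetophenones.

Step 4
Reactants: 6 (E)-3-(3,4-dimethoxyphenyl)prop-2-en-1-ol
Product: 7 (E)-3-(3,4-dimethoxyphenyl)prop-2-en-1-yl methyl carbonate
Conditions: ClCO2Me (1.2 equiv), pyridine (1.5 equiv), CH2Cl2, 0 °C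
Reagents that add atoms: methyl chloroformate, COC(=O)Cl
Why: O-acylation of a primary allylic alcohol to the carbonate leaving group required for the allylic substitution; the alkene geometry is untouched.

Step 5
Reactants: 5 1-[3-(benzyloxy)-6-hydroxy-2,4-dimethoxyphenyl]ethan-1-one; 7 (E)-3-(3,4-dimethoxyphenyl)prop-2-en-1-yl methyl carbonate
Product: 9 1-[3-(benzyloxy)-6-{[(1S)-1-(3,4-dimethoxyphenyl)prop-2-en-1-yl]oxy}-2,4-dimethoxyphenyl]ethan-1-one, via lithium 2-acetyl-4-(benzyloxy)-3,5-dimethoxyphenolate 8 (not isolated)
Conditions: 5, LiN(SiMe3)2 (1.0 equiv), THF, 0 °C; then 7 (1.2 equiv), [Ir(cod)Cl]2 (2 mol%), (Sa,Sc,Sc)-O,O′-(1,1′-binaphthyl-2,2′-diyl) N,N-bis(1-phenylethyl)phosphoramidite (4 mol%, pre-activated with n-PrNH2 at 50 °C and evaporated), THF, rt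
Reagents that add atoms: none
Why: Iridium-catalysed asymmetric allylic etherification with an aryloxide; the cyclometalated iridium phosphoramidite ionises 7 to an allyl complex, and 8 attacks the aryl-substituted terminus on the face left open by the ligand, which gives the branched ether and sets C2 as S under catalyst control. One equivalent of base deprotonates only the phenol, so the methyl ketone is not enolised and O-alkylation should prevail.

Step 6
Reactants: 9 1-[3-(benzyloxy)-6-{[(1S)-1-(3,4-dimethoxyphenyl)prop-2-en-1-yl]oxy}-2,4-dimethoxyphenyl]ethan-1-one
Product: 10 tert-butyl({1-[3-(benzyloxy)-6-{[(1S)-1-(3,4-dimethoxyphenyl)prop-2-en-1-yl]oxy}-2,4-dimethoxyphenyl]ethenyl}oxy)dimethylsilane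
Conditions: TBSOTf (1.3 equiv), Et3N (3 equiv), CH2Cl2, −78 → 0 °C; NaHCO3 quench, Et3N-deactivated silica
Reagents that add atoms: tert-butyldimethylsilyl trifluoromethanesulfonate, CC(C)(C)[Si](C)(C)OS(=O)(=O)C(F)(F)F
Why: Soft enolisation of a methyl ketone (O-silylation of the carbonyl, then deprotonation of the only α-carbon by the amine); the excess amine buffers the Lewis acidity of the silyl triflate so that the doubly activated allyl aryl ether should not ionise, and C2 is not involved.

Step 7
Reactants: 10 tert-butyl({1-[3-(benzyloxy)-6-{[(1S)-1-(3,4-dimethoxyphenyl)prop-2-en-1-yl]oxy}-2,4-dimethoxyphenyl]ethenyl}oxy)dimethylsilane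
Product: 11 (2S)-6-(benzyloxy)-4-[(tert-butyldimethylsilyl)oxy]-2-(3,4-dimethoxyphenyl)-5,7-dimethoxy-2H-chromene
Conditions: second-generation Grubbs catalyst (H2IMes)(PCy3)Cl2Ru=CHPh (5–8 mol%, two portions), 1,4-benzoquinone (15 mol%), degassed toluene (0.01 M), 70 °C, Ar sparge, dark
Reagents that add atoms: none
Why: The catalyst loads onto the monosubstituted vinyl group of 10, the only unhindered alkene, to give a ruthenium alkylidene at the future C3; this adds across the 1,1-disubstituted silyl enol ether with ruthenium on the terminal methylene, and cycloreversion of the ruthenacyclobutane releases 11 and a ruthenium methylidene that carries the chain while ethylene leaves the solution. The closest known reaction type is the ring-closing metathesis of silyl enol ethers with terminal alkenes to cyclic silyl enol ethers, which includes benzo-fused six-membered nitrogen and oxygen heterocycles. Ring C closes as a six-membered ring with the new C3=C4 bond endocyclic; both arms are held ortho on ring A, which favours closure over dimerisation, and dilution helps further. No stereocentre is formed: C2 was fixed in step 5 and is not a reacting centre, so its configuration is carried over as long as the allylic C2–H is not touched. The selectivity needed is therefore chemoselectivity: initiation at the vinyl group and not at the hindered enol ether is secured by the substitution pattern of 10, and double-bond migration through ruthenium hydrides, which would destroy C2, is held back by 1,4-benzoquinone and by sweeping out ethylene. The electron-rich enol ether, flanked by the C5 methoxy group and the silyloxy group, is the slow partner, which is why the N-heterocyclic-carbene catalyst and moderate heating are chosen; light is excluded because 2-aryl-2H-chromenes can open electrocyclically.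

Step 8
Reactants: 11 (2S)-6-(benzyloxy)-4-[(tert-butyldimethylsilyl)oxy]-2-(3,4-dimethoxyphenyl)-5,7-dimethoxy-2H-chromene
Product: 12 (2S)-6-(benzyloxy)-2-(3,4-dimethoxyphenyl)-5,7-dimethoxychroman-4-one
Conditions: Bu4NF (1.1 equiv), AcOH (1.5 equiv), THF, 0 °C
Reagents that add atoms: none
Why: Fluoride-induced cleavage of the silyl enol ether with a proton source present; the enolate is protonated at C3 as it forms, so it should have no lifetime in which to expel O1 and open ring C, and C2 should stay S.

Step 9
Reactants: 12 (2S)-6-(benzyloxy)-2-(3,4-dimethoxyphenyl)-5,7-dimethoxychroman-4-one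
Product: 13 (2S)-2-(3,4-dimethoxyphenyl)-6-hydroxy-5,7-dimethoxychroman-4-one (CNP0313204.1)
Conditions: H2 (1 atm), 10% Pd/C, EtOAc, rt
Reagents that add atoms: none
Why: Hydrogenolysis of the aryl benzyl ether under neutral conditions; the electron-rich aryl ketone and the ring C–O bond of flavanones normally survive one atmosphere of hydrogen for the time needed, and no base or acid is present that could affect C2.

## Compound list

1 | syringaldehyde (4-hydroxy-3,5-dimethoxybenzaldehyde) | COc1cc(C=O)cc(OC)c1O | starting material
2 | 4-hydroxy-3,5-dimethoxyphenyl formate | COc1cc(OC=O)cc(OC)c1O | intermediate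
3 | 2,6-dimethoxybenzene-1,4-diol | COc1cc(O)cc(OC)c1O | intermediate
4 | 1-(3,6-dihydroxy-2,4-dimethoxyphenyl)ethan-1-one | CC(=O)c1c(O)cc(OC)c(O)c1OC | intermediate
5 | 1-[3-(benzyloxy)-6-hydroxy-2,4-dimethoxyphenyl]ethan-1-one | CC(=O)c1c(O)cc(OC)c(OCc2ccccc2)c1OC | intermediate
6 | (E)-3-(3,4-dimethoxyphenyl)prop-2-en-1-ol | COc1ccc(/C=C/CO)cc1OC | starting material
7 | (E)-3-(3,4-dimethoxyphenyl)prop-2-en-1-yl methyl carbonate | COC(=O)OC/C=C/c1ccc(OC)c(OC)c1 | intermediate
8 | lithium 2-acetyl-4-(benzyloxy)-3,5-dimethoxyphenolate | [Li+].CC(=O)c1c([O-])cc(OC)c(OCc2ccccc2)c1OC | intermediate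
9 | 1-[3-(benzyloxy)-6-{[(1S)-1-(3,4-dimethoxyphenyl)prop-2-en-1-yl]oxy}-2,4-dimethoxyphenyl]ethan-1-one | CC(=O)c1c(O[C@@H](C=C)c2ccc(OC)c(OC)c2)cc(OC)c(OCc2ccccc2)c1OC | intermediate
10 | tert-butyl({1-[3-(benzyloxy)-6-{[(1S)-1-(3,4-dimethoxyphenyl)prop-2-en-1-yl]oxy}-2,4-dimethoxyphenyl]ethenyl}oxy)dimethylsilane | C=C(O[Si](C)(C)C(C)(C)C)c1c(O[C@@H](C=C)c2ccc(OC)c(OC)c2)cc(OC)c(OCc2ccccc2)c1OC | intermediate
11 | (2S)-6-(benzyloxy)-4-[(tert-butyldimethylsilyl)oxy]-2-(3,4-dimethoxyphenyl)-5,7-dimethoxy-2H-chromene | COc1ccc([C@@H]2C=C(O[Si](C)(C)C(C)(C)C)c3c(cc(OC)c(OCc4ccccc4)c3OC)O2)cc1OC | intermediate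
12 | (2S)-6-(benzyloxy)-2-(3,4-dimethoxyphenyl)-5,7-dimethoxychroman-4-one | COc1ccc([C@@H]2CC(=O)c3c(cc(OC)c(OCc4ccccc4)c3OC)O2)cc1OC | intermediate
13 | (2S)-2-(3,4-dimethoxyphenyl)-6-hydroxy-5,7-dimethoxychroman-4-one | COc1ccc([C@@H]2CC(=O)c3c(cc(OC)c(O)c3OC)O2)cc1OC | target

## Step count and least certain steps

Total step count: 9. Longest linear sequence: 8 (steps 1, 2, 3, 5, 6, 7, 8, 9); step 4 is a one-step side branch.

**Step 7, the key step.** The most likely failure is a stalled ring closure. The alkylidene formed at the vinyl group may not engage the twisted, electron-rich enol ether, which is flanked by two ortho substituents. The catalyst then decays to ruthenium hydrides, and these shift the allylic double bond into conjugation and erase C2; the vinyl groups may also dimerise. The fallback gives up the metathesis. It sets out from 5 and returns at 12. Condensation of 5 with N,N-dimethylformamide dimethyl acetal should give the enaminone (E)-1-[3-(benzyloxy)-6-hydroxy-2,4-dimethoxyphenyl]-3-(dimethylamino)prop-2-en-1-one F1. Acid-promoted cyclisation with loss of dimethylamine leads to 6-(benzyloxy)-5,7-dimethoxy-4H-chromen-4-one F2. Asymmetric conjugate addition of 3,4-dimethoxyphenylboronic acid to F2 in the presence of water, catalysed by Pd(OCOCF3)2 and the enantiomer of a tert-butyl pyridine–oxazoline ligand that delivers the (2S) product, gives 12.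

**Step 5.** The aryloxide 8 is chelated and stabilised by the acetyl group, so O-allylation may be slow. This would leave room for linear ether formation and for loss of enantiopurity by re-ionisation of the product, because the acyl-aryloxide is a good leaving group and the allyl cation is stabilised by the dimethoxyphenyl ring. The fallback runs the same allylation on a phenol without the carbonyl group and adds the acetyl group afterwards. It sets out from 1 and 7 and returns at 9. Benzylation of 1 (BnBr, K2CO3) gives 4-(benzyloxy)-3,5-dimethoxybenzaldehyde F3. Baeyer–Villiger oxidation with mCPBA gives 4-(benzyloxy)-3,5-dimethoxyphenyl formate F4, and methanolysis (catalytic K2CO3, MeOH) gives 4-(benzyloxy)-3,5-dimethoxyphenol F5. Bromination with one equivalent of NBS at low temperature gives 4-(benzyloxy)-2-bromo-3,5-dimethoxyphenol F6; the two free positions of F5 are equivalent. F6 is deprotonated with LiN(SiMe3)2 to lithium 4-(benzyloxy)-2-bromo-3,5-dimethoxyphenolate F7 and allylated with 7 under the catalyst of step 5, giving 2-(benzyloxy)-4-bromo-5-{[(1S)-1-(3,4-dimethoxyphenyl)prop-2-en-1-yl]oxy}-1,3-dimethoxybenzene F8. Bromine–lithium exchange with two equivalents of tert-butyllithium at −78 °C gives [3-(benzyloxy)-6-{[(1S)-1-(3,4-dimethoxyphenyl)prop-2-en-1-yl]oxy}-2,4-dimethoxyphenyl]lithium F9, which is acylated at once at that temperature with N-methoxy-N-methylacetamide and quenched with aqueous NH4Cl to give 9.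

**Step 8.** The tert-butyldimethylsilyl enol ether is fairly robust, and while it is being cleaved C2 may lose its configuration through reversible opening of ring C. This can occur by retro-oxa-Michael reaction of a transient enolate or by acid-promoted ionisation of the C2–O1 bond, which is benzylic to an electron-rich ring. The fallback changes the silyl group so that neither fluoride nor base is needed. It sets out from 9 and returns at 12. Silylation of 9 with TMSOTf and Et3N gives {[1-(3-(benzyloxy)-6-{[(1S)-1-(3,4-dimethoxyphenyl)prop-2-en-1-yl]oxy}-2,4-dimethoxyphenyl)ethenyl]oxy}trimethylsilane F10. Ring-closing metathesis as in step 7 gives {[(2S)-6-(benzyloxy)-2-(3,4-dimethoxyphenyl)-5,7-dimethoxy-2H-chromen-4-yl]oxy}trimethylsilane F11, which is hydrolysed to 12 by dilute aqueous citric acid during the work-up.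

**Step 9.** The benzyl ether is flanked by two methoxy groups and may be cleaved slowly. Over-reduction could then compete, either by hydrogenolytic opening of the benzylic C2–O1 bond of ring C or by reduction of the aryl ketone. The fallback replaces reduction by acidolysis and converts 12 directly into 13 with trifluoroacetic acid and pentamethylbenzene as cation scavenger at room temperature. It makes no new intermediate.

## Further compounds

F1 | step 7 | (E)-1-[3-(benzyloxy)-6-hydroxy-2,4-dimethoxyphenyl]-3-(dimethylamino)prop-2-en-1-one | CN(C)/C=C/C(=O)c1c(O)cc(OC)c(OCc2ccccc2)c1OC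
F2 | step 7 | 6-(benzyloxy)-5,7-dimethoxy-4H-chromen-4-one | O=c1ccoc2cc(OC)c(OCc3ccccc3)c(OC)c12
F3 | step 5 | 4-(benzyloxy)-3,5-dimethoxybenzaldehyde | COc1cc(C=O)cc(OC)c1OCc1ccccc1
F4 | step 5 | 4-(benzyloxy)-3,5-dimethoxyphenyl formate | COc1cc(OC=O)cc(OC)c1OCc1ccccc1
F5 | step 5 | 4-(benzyloxy)-3,5-dimethoxyphenol | COc1cc(O)cc(OC)c1OCc1ccccc1
F6 | step 5 | 4-(benzyloxy)-2-bromo-3,5-dimethoxyphenol | COc1cc(O)c(Br)c(OC)c1OCc1ccccc1
F7 | step 5 | lithium 4-(benzyloxy)-2-bromo-3,5-dimethoxyphenolate | [Li+].COc1cc([O-])c(Br)c(OC)c1OCc1ccccc1
F8 | step 5 | 2-(benzyloxy)-4-bromo-5-{[(1S)-1-(3,4-dimethoxyphenyl)prop-2-en-1-yl]oxy}-1,3-dimethoxybenzene | COc1cc(O[C@@H](C=C)c2ccc(OC)c(OC)c2)c(Br)c(OC)c1OCc1ccccc1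
F9 | step 5 | [3-(benzyloxy)-6-{[(1S)-1-(3,4-dimethoxyphenyl)prop-2-en-1-yl]oxy}-2,4-dimethoxyphenyl]lithium | COc1cc(O[C@@H](C=C)c2ccc(OC)c(OC)c2)c([Li])c(OC)c1OCc1ccccc1
F10 | step 8 | {[1-(3-(benzyloxy)-6-{[(1S)-1-(3,4-dimethoxyphenyl)prop-2-en-1-yl]oxy}-2,4-dimethoxyphenyl)ethenyl]oxy}trimethylsilane | C=C(O[Si](C)(C)C)c1c(O[C@@H](C=C)c2ccc(OC)c(OC)c2)cc(OC)c(OCc2ccccc2)c1OC
F11 | step 8 | {[(2S)-6-(benzyloxy)-2-(3,4-dimethoxyphenyl)-5,7-dimethoxy-2H-chromen-4-yl]oxy}trimethylsilane | COc1ccc([C@@H]2C=C(O[Si](C)(C)C)c3c(cc(OC)c(OCc4ccccc4)c3OC)O2)cc1OC
F0 | step 9 | none | none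
A1 | alternative 1 | (2S)-6-(benzyloxy)-2-(3,4-dimethoxyphenyl)-5,7-dihydroxychroman-4-one | COc1ccc([C@@H]2CC(=O)c3c(cc(O)c(OCc4ccccc4)c3O)O2)cc1OC
A2 | alternative 1 | ethyl 2-(benzyloxy)-4-[(2S)-2-(3,4-dimethoxyphenyl)-4-oxo-3,4-dihydro-2H-pyran-6-yl]-3-oxobutanoate | CCOC(=O)C(OCc1ccccc1)C(=O)CC1=CC(=O)C[C@@H](c2ccc(OC)c(OC)c2)O1
A3 | alternative 2 | (2R)-6-(benzyloxy)-2-(3,4-dimethoxyphenyl)-5,7-dimethoxy-2H-chromene-3-carbaldehyde | COc1ccc([C@@H]2C(C=O)=Cc3c(cc(OC)c(OCc4ccccc4)c3OC)O2)cc1OC
A4 | alternative 2 | 3-(benzyloxy)-6-hydroxy-2,4-dimethoxybenzaldehyde | O=Cc1c(O)cc(OC)c(OCc2ccccc2)c1OC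
A5 | alternative 2 | (E)-3-(3,4-dimethoxyphenyl)prop-2-enal | COc1ccc(/C=C/C=O)cc1OC
A6 | alternative 3 | (2S)-6-(benzyloxy)-4,4-diethoxy-2-(3,4-dimethoxyphenyl)-5,7-dimethoxychroman | COc1ccc([C@@H]2CC(OCC)(OCC)c3c(cc(OC)c(OCc4ccccc4)c3OC)O2)cc1OC
A7 | alternative 3 | 2-(benzyloxy)-5-[(3,4-dimethoxyphenyl)(methoxy)methoxy]-1,3-dimethoxybenzene (racemic) | COc1ccc(C(OC)Oc2cc(OC)c(OCc3ccccc3)c(OC)c2)cc1OC
A8 | alternative 3 | 1,1-diethoxyethene | C=C(OCC)OCC
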